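- Start from a one-step world, G + L → J with Q merely speeding it, and expect J in Monday's run to climb towards the 250 mM of G, the limiting reagent, which is less than the 750 mM of L; then see that Monday's readings stand at 53 mM at 17 h and at 68 mM at 43 h.

the same everywhere: Q 2.50 mM
- Monday's: G 250 mM; L 750 mM
- Thursday's: G 100 mM; L 600 mM
- Wednesday's: G 250 mM; L 1100 mM
- Friday's: G 380 mM; L 750 mM
- Tuesday's: G 250 mM; L 750 mM; time 110 h

- Monday's run (time / h: [J] / mM): 8.6: 43; 17: 53; 26: 56; 34: 52; 43: 68
- Thursday's run (time / h: [J] / mM): 8.6: 33; 17: 49; 26: 45; 34: 44; 43: 54
- Wednesday's run (time / h: [J] / mM): 8.6: 47; 17: 66; 26: 53; 34: 56; 43: 58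
- Friday's run (time / h: [J] / mM): 8.6: 37; 17: 55; 26: 53; 34: 48; 43: 62

(readings scatter by 4 mM)

* the power of [L] that the first rate follows, about the charge of the Monday's run; measure it at two percent of G made into J
* the power of [G] that the first rate follows, about the charge of the Monday's run; measure it at two percent of G made into J (one fixed amount of J, the same in the runs compared)
* J in the Tuesday's run at 110 h, as a share of the G charged

- Overall: G + L -> J, with Q as catalyst.
- Constant volume, constant temperature.
- A reading of a species includes what of it is bound.
- An order is taken over about fifteen percent of the charge, up and down.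

- Fold the late readings and the catalyst into one dimensionless number, the turnover number N: take the mean [J] from 17 h on and divide it by the [Q] charge, which tells how many J each Q charged has made once the climb has flattened, and find for Monday's run 22.9.

- Test whether one number is enough: Thursday's run gives 19.2, Wednesday's 23.3 and Friday's 21.8, so from Thursday's run to Friday's N rises by a factor of 1.14 while [G] at the start rises by 3.80 and [L] at the start by 1.25; but Thursday's N lies 3.70 below Monday's, against a scatter of about 0.800 on such a mean, so one number does not cover every charge, and Tuesday's run must take the N of Monday's, whose charge it repeats.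

- Read my own figure for Tuesday's run as N times [Q] over [G], which gives 22.9% if J climbs no further by 110 h, and leave the orders unread, since Monday's first reading, 43 mM, is already past the two percent of G at which they are asked.

- Set beside this the forecast, which gives 0.3 for the order in L, 0 for the order in G and 25% for Tuesday's run, slightly above my figure, on the ground that “the likely cause is catalyst death”.

- Take the flask's answers: the orders are 0.70 in L and 0.31 in G, both above the forecast's, while Tuesday's run gives 23.5%, which is N = 23.5 against Monday's 22.9.

    Q + G → QG (290.2 M⁻¹ h⁻¹)
    QG + L → J + Q (38.16 M⁻¹ h⁻¹)
    Q + Ky → Zu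
    2 L → Xo (1.739 M⁻¹ h⁻¹)

- Carry N to Thursday's run, where the J made comes to half of that run's charge at 48.0 h, which is N = 20.0 against the 19.2 read from its readings. Tuesday's N stands at 23.5 at 110 h because L goes to Xo: without that step the same run makes J up to 100% of G instead of 23.5%.

The earlier runs and the new flask are simulated with made-up constants; scatter was added.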